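**Retrosynthetic overview**

- Feature: C4–C5 and C6–C7 of the heptane chain are two acetaldehyde units carrying 3,5-syn oxygens, joined to a C1–C3 arylpropanoid unit whose (S)-C2 carbinol and 4-hydroxyphenyl ring are the skeleton of L-tyrosine.
- C7–aryl bond: the guaiacyl ring is added as an aryl Grignard reagent to the lactol carbon C7; the benzylic C7 oxygen is then removed by hydrogenolysis.
- C5–C6 and C3–C4 bonds: one aldolase-catalysed tandem addition of two acetaldehydes to a tyrosine-derived (S)-2-alkoxy-3-arylpropanal sets C3 and C5.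
- Rings: the only ring built is the six-membered lactol (O3, C3–C7), closed in the enzymatic step and reopened at C7 by the Grignard reagent; the target itself is acyclic.
- Protection: O2 and the tyrosyl phenol travel as MOM ethers, the guaiacyl phenol as a benzyl ether.

Key step: step 5

Assumption: with a free C2 hydroxyl the first aldol product would close to a five-membered lactol and leave the cycle after one acetaldehyde, so the acceptor carries O2 (and the phenol) as MOM ethers; an aldolase variant that turns over this α-branched (S)-acceptor is assumed to be found by screening.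

**Step 1**
Reactants: 1 L-tyrosine
Product: 4 (S)-2-hydroxy-3-(4-hydroxyphenyl)propanoic acid, via diazonium carboxylate 2 (not isolated), via alpha-lactone 3 (not isolated)
Conditions: NaNO2 (slow addition), 1 M aq. H2SO4, 0 °C → rt
Reagents that add atoms: water, O
Why: Diazotisation of an α-amino acid (Van Slyke-type hydroxy-deamination) should give net retention, because the carboxylate displaces dinitrogen from 2 with inversion to α-lactone 3 and water opens 3 with a second inversion, so C2 stays (S).

**Step 2**
Reactants: 4 (S)-2-hydroxy-3-(4-hydroxyphenyl)propanoic acid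
Product: 5 methyl (S)-2-hydroxy-3-(4-hydroxyphenyl)propanoate
Conditions: MeOH, H2SO4 (cat.), reflux
Reagents that add atoms: methanol, CO
Why: Fischer esterification under acid catalysis should esterify only the carboxylic acid, leaving the phenol, the secondary alcohol and the configuration at C2 untouched.

**Step 3**
Reactants: 5 methyl (S)-2-hydroxy-3-(4-hydroxyphenyl)propanoate
Product: 6 methyl (S)-2-(methoxymethoxy)-3-[4-(methoxymethoxy)phenyl]propanoate
Conditions: MOMCl (3 equiv), i-Pr2NEt (4 equiv), Bu4NI (cat.), CH2Cl2, 0 → 40 °C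
Reagents that add atoms: chloromethyl methyl ether (MOMCl), COCCl
Why: Williamson-type O-alkylation with the reactive α-chloro ether under amine base should cap both the phenol and the C2 hydroxyl as MOM acetals without deprotonating the α-carbon, so C2 stays (S).

**Step 4**
Reactants: 6 methyl (S)-2-(methoxymethoxy)-3-[4-(methoxymethoxy)phenyl]propanoate
Product: 7 (S)-2-(methoxymethoxy)-3-[4-(methoxymethoxy)phenyl]propanal
Conditions: i-Bu2AlH (DIBAL-H, 1.1 equiv), CH2Cl2, −78 °C; MeOH quench, aq. potassium sodium tartrate; used at once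
Reagents that add atoms: none
Why: Partial reduction of an ester by DIBAL-H should stop at the aldehyde because the tetrahedral aluminium hemiacetal, chelated by the α-MOM oxygen, is stable at −78 °C and collapses only on work-up, and no base is present to epimerise C2.

**Step 5**
Reactants: 7 (S)-2-(methoxymethoxy)-3-[4-(methoxymethoxy)phenyl]propanal; 8 acetaldehyde (two equivalents incorporated)
Product: 11 (4R,6S)-6-[(1S)-1-(methoxymethoxy)-2-[4-(methoxymethoxy)phenyl]ethyl]oxane-2,4-diol (anomeric mixture), via mono-aldol 9 (not isolated), via open-chain dihydroxy aldehyde 10 (not isolated)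
Conditions: 2-deoxy-D-ribose-5-phosphate aldolase (acetaldehyde-tolerant variant of the Escherichia coli enzyme, cell-free extract), 8 (2.5 equiv, slow feed), triethanolamine buffer (0.1 M, pH 7.5), DMSO (10% v/v), 25 °C
Reagents that add atoms: none
Why: The enzyme condenses acetaldehyde 8 with its active-site lysine to an enamine, which adds to the si face of the aldehyde carbon of 7 (C3 of the chain) and releases β-hydroxy aldehyde 9 after hydrolysis (C3–C4 bond); because O2 is a MOM ether, 9 has no hydroxyl that can reach its aldehyde in a five- or six-membered ring, so it stays open and is accepted a second time with the same facial sense to give 10 (C5–C6 bond). The closest known reaction type is the aldolase-catalysed tandem addition of two acetaldehydes to α-chloro-, α-methoxy- and α,α-dimethoxyacetaldehyde, which ends in 6-substituted 2,4-dideoxypyranose lactols. The single ring closes by hemiacetal formation, a 6-exo-trig addition of the C3 hydroxyl to the C7 aldehyde of 10, and this lactolisation removes the aldehyde and stops chain growth. Both new carbinols are set by the enzyme (catalyst control): the same topicity twice should give (S) at C3 and the 3,5-syn relation, the second centre being (R) by the CIP rules in 10 and 11 and becoming (S)-C5 of the target, while C2 comes unchanged from tyrosine. The step needs the second addition to outrun any trapping of 9 and the enzyme's sense of addition to override the resident C2 centre; the MOM ether at O2 secures the first, and the second rests on enzyme control, with the (S)-acceptor (the L-type α-centre that the wild-type enzyme turns over slowly) as the main uncertainty. Slow feeding of 8 should keep the self-condensation of acetaldehyde in the background.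

**Step 6**
Reactants: 12 4-bromo-2-methoxyphenol
Product: 13 1-(benzyloxy)-4-bromo-2-methoxybenzene
Conditions: BnBr, K2CO3, acetone, reflux
Reagents that add atoms: benzyl bromide, BrCc1ccccc1
Why: Williamson ether synthesis of the phenoxide with benzyl bromide should give the benzyl ether, which masks the acidic phenol for Grignard formation and is removed later by hydrogenolysis.

**Step 7**
Reactants: 11 (4R,6S)-6-[(1S)-1-(methoxymethoxy)-2-[4-(methoxymethoxy)phenyl]ethyl]oxane-2,4-diol; 13 1-(benzyloxy)-4-bromo-2-methoxybenzene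
Product: 16 (1RS,3S,5S,6S)-1-[4-(benzyloxy)-3-methoxyphenyl]-6-(methoxymethoxy)-7-[4-(methoxymethoxy)phenyl]heptane-1,3,5-triol (C1 epimers), via arylmagnesium bromide 14 (not isolated), via ring-opened bis(bromomagnesium) alkoxide 15 (not isolated)
Conditions: 13, Mg turnings, I2 (cat.), THF, 50 °C (gives 14, 5 equiv); then 11, THF, 0 °C → rt; aq. NH4Cl
Reagents that add atoms: none
Why: Grignard addition to a lactol: two equivalents of 14 deprotonate the two hydroxyl groups of 11, the lactol alkoxide opens to the aldehyde bis(bromomagnesium) alkoxide 15, and a further equivalent of 14 adds to the C7 carbonyl of 15 to form the C7–aryl bond; the configuration of the new benzylic carbinol does not matter because this oxygen is removed in step 8.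

**Step 8**
Reactants: 16 (1RS,3S,5S,6S)-1-[4-(benzyloxy)-3-methoxyphenyl]-6-(methoxymethoxy)-7-[4-(methoxymethoxy)phenyl]heptane-1,3,5-triol
Product: 17 (2S,3S,5S)-7-(4-hydroxy-3-methoxyphenyl)-2-(methoxymethoxy)-1-[4-(methoxymethoxy)phenyl]heptane-3,5-diol
Conditions: H2 (3 bar), Pd(OH)2/C, EtOH–AcOH (4:1), 40 °C
Reagents that add atoms: none
Why: Catalytic hydrogenolysis should first cleave the O-benzyl ether and then the benzylic C7–O bond, which is activated by the freed para-hydroxyl, while the non-benzylic carbinols at C3 and C5 and both MOM ethers survive.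

**Step 9**
Reactants: 17 (2S,3S,5S)-7-(4-hydroxy-3-methoxyphenyl)-2-(methoxymethoxy)-1-[4-(methoxymethoxy)phenyl]heptane-3,5-diol
Product: 18 (2S,3S,5S)-7-(4-hydroxy-3-methoxyphenyl)-1-(4-hydroxyphenyl)heptane-2,3,5-triol (CNP0232775.1)
Conditions: conc. aq. HCl (cat.), MeOH, 40 °C
Reagents that add atoms: none
Why: Acid-catalysed acetal exchange (methanolysis of the two MOM ethers to dimethoxymethane) should free the C2 hydroxyl and the phenol without touching the carbinol stereocentres, none of which can ionise under these conditions.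

**Compound list**

1 | L-tyrosine | N[C@@H](Cc1ccc(O)cc1)C(=O)O | starting material
2 | (S)-2-diazonio-3-(4-hydroxyphenyl)propanoate | N#[N+][C@@H](Cc1ccc(O)cc1)C(=O)[O-] | intermediate
3 | (R)-3-(4-hydroxybenzyl)oxiran-2-one | O=C1O[C@@H]1Cc1ccc(O)cc1 | intermediate
4 | (S)-2-hydroxy-3-(4-hydroxyphenyl)propanoic acid | O[C@@H](Cc1ccc(O)cc1)C(=O)O | intermediate
5 | methyl (S)-2-hydroxy-3-(4-hydroxyphenyl)propanoate | COC(=O)[C@@H](O)Cc1ccc(O)cc1 | intermediate
6 | methyl (S)-2-(methoxymethoxy)-3-[4-(methoxymethoxy)phenyl]propanoate | COC(=O)[C@@H](OCOC)Cc1ccc(OCOC)cc1 | intermediate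
7 | (S)-2-(methoxymethoxy)-3-[4-(methoxymethoxy)phenyl]propanal | O=C[C@@H](OCOC)Cc1ccc(OCOC)cc1 | intermediate
8 | acetaldehyde | CC=O | starting material
9 | (3S,4S)-3-hydroxy-4-(methoxymethoxy)-5-[4-(methoxymethoxy)phenyl]pentanal | O=CC[C@H](O)[C@@H](OCOC)Cc1ccc(OCOC)cc1 | intermediate
10 | (3R,5S,6S)-3,5-dihydroxy-6-(methoxymethoxy)-7-[4-(methoxymethoxy)phenyl]heptanal | O=CC[C@H](O)C[C@H](O)[C@@H](OCOC)Cc1ccc(OCOC)cc1 | intermediate
11 | (4R,6S)-6-[(1S)-1-(methoxymethoxy)-2-[4-(methoxymethoxy)phenyl]ethyl]oxane-2,4-diol, anomeric mixture | OC1C[C@H](O)C[C@@H]([C@@H](OCOC)Cc2ccc(OCOC)cc2)O1 | intermediate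
12 | 4-bromo-2-methoxyphenol | COc1cc(Br)ccc1O | starting material
13 | 1-(benzyloxy)-4-bromo-2-methoxybenzene | COc1cc(Br)ccc1OCc1ccccc1 | intermediate
14 | [4-(benzyloxy)-3-methoxyphenyl]magnesium bromide | COc1cc([Mg]Br)ccc1OCc1ccccc1 | intermediate
15 | bis(bromomagnesium) 3,5-dialkoxide of (3R,5S,6S)-3,5-dihydroxy-6-(methoxymethoxy)-7-[4-(methoxymethoxy)phenyl]heptanal (ring-opened form of doubly deprotonated 11) | O=CC[C@H](O[Mg]Br)C[C@H](O[Mg]Br)[C@@H](OCOC)Cc1ccc(OCOC)cc1 | intermediate
16 | (1RS,3S,5S,6S)-1-[4-(benzyloxy)-3-methoxyphenyl]-6-(methoxymethoxy)-7-[4-(methoxymethoxy)phenyl]heptane-1,3,5-triol | COc1cc(C(O)C[C@H](O)C[C@H](O)[C@@H](OCOC)Cc2ccc(OCOC)cc2)ccc1OCc1ccccc1 | intermediate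
17 | (2S,3S,5S)-7-(4-hydroxy-3-methoxyphenyl)-2-(methoxymethoxy)-1-[4-(methoxymethoxy)phenyl]heptane-3,5-diol | COc1cc(CC[C@H](O)C[C@H](O)[C@@H](OCOC)Cc2ccc(OCOC)cc2)ccc1O | intermediate
18 | (2S,3S,5S)-7-(4-hydroxy-3-methoxyphenyl)-1-(4-hydroxyphenyl)heptane-2,3,5-triol | COc1cc(CC[C@H](O)C[C@H](O)[C@@H](O)Cc2ccc(O)cc2)ccc1O | target

**Step count**

Total steps: 9. Longest linear sequence: 8 steps (steps 1–5 and 7–9, from L-tyrosine); step 6 is a one-step side branch.

**Steps most likely to fail**

1. Step 5. The bulky α-branched (S)-acceptor may be turned over too slowly, so that self-condensation of acetaldehyde takes over. Slow epimerisation of C2 in the buffer, combined with faster turnover of the (R)-acceptor, could also erode the C2 configuration. The fallback sets out from 7 and comes back at 11, and builds the same lactol by substrate-controlled chemistry. A chelation-controlled vinylogous Mukaiyama aldol addition of 1-methoxy-1,3-bis(trimethylsilyloxy)buta-1,3-diene to 7 (MgBr2·OEt2, CH2Cl2, −78 → −20 °C) is used first; the magnesium chelate between the aldehyde oxygen and the O2 MOM ether should direct attack to the 2,3-syn product, methyl (5S,6S)-5-hydroxy-6-(methoxymethoxy)-7-[4-(methoxymethoxy)phenyl]-3-oxoheptanoate F1. Narasaka–Prasad reduction (Et2BOMe, NaBH4, THF–MeOH, −78 °C) should then give the 3,5-syn diol methyl (3R,5S,6S)-3,5-dihydroxy-6-(methoxymethoxy)-7-[4-(methoxymethoxy)phenyl]heptanoate F2. Lactonisation (pyridinium p-toluenesulfonate, toluene, 60 °C) should give (4R,6S)-4-hydroxy-6-[(1S)-1-(methoxymethoxy)-2-[4-(methoxymethoxy)phenyl]ethyl]oxan-2-one F3, and i-Bu2AlH (CH2Cl2, −78 °C) should reduce F3 to lactol 11.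

2. Step 7. The bromomagnesium alkoxides of the unprotected lactol may aggregate and keep the ring closed, or the opened β-alkoxy aldehyde may be enolised by the basic reagent (then β-elimination or retro-aldol) instead of being attacked. The fallback sets out from 11 and comes back at 18, and avoids carbonyl addition and the benzylic alcohol altogether. NaBH4 (MeOH, 0 °C) should reduce 11 to (3S,5S,6S)-6-(methoxymethoxy)-7-[4-(methoxymethoxy)phenyl]heptane-1,3,5-triol F4. A primary-selective Appel reaction (CBr4, PPh3, CH2Cl2, 0 °C) should give (3R,5S,6S)-1-bromo-6-(methoxymethoxy)-7-[4-(methoxymethoxy)phenyl]heptane-3,5-diol F5. In parallel, 12 is protected (MOMCl, i-Pr2NEt, CH2Cl2) as 4-bromo-2-methoxy-1-(methoxymethoxy)benzene F6. A nickel-catalysed reductive cross-electrophile coupling of F5 with F6 (NiI2, 4,4'-di-tert-butyl-2,2'-bipyridine, Zn dust, NaI, pyridine, DMPU, 60 °C), which tolerates free hydroxyls, should give (2S,3S,5S)-7-[3-methoxy-4-(methoxymethoxy)phenyl]-2-(methoxymethoxy)-1-[4-(methoxymethoxy)phenyl]heptane-3,5-diol F7. The conditions of step 9 (HCl, MeOH) then remove the three MOM ethers of F7 to give 18.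

3. Step 8. After debenzylation, acid-promoted ionisation of the para-hydroxybenzylic alcohol and capture of the cation by the C3 hydroxyl may close a 2-aryl-tetrahydropyran faster than the C7–O bond is hydrogenolysed, or the reduction may stall at the benzylic alcohol. The fallback sets out from 16 and comes back at 17, and removes the C7 oxygen under basic conditions. Neutral hydrogenolysis (H2, Pd/C, EtOAc, rt) should cleave only the benzyl ether and give (1RS,3S,5S,6S)-1-(4-hydroxy-3-methoxyphenyl)-6-(methoxymethoxy)-7-[4-(methoxymethoxy)phenyl]heptane-1,3,5-triol F8. Heating F8 with excess NaBH4 in aq. NaOH–EtOH (70 °C) should expel hydroxide from the phenoxide to form the para-quinone methide, which borohydride reduces by 1,6-hydride addition to give 17; the MOM ethers are stable to base.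

**Further compounds**

F1 | step 5 | methyl (5S,6S)-5-hydroxy-6-(methoxymethoxy)-7-[4-(methoxymethoxy)phenyl]-3-oxoheptanoate | COC(=O)CC(=O)C[C@H](O)[C@@H](OCOC)Cc1ccc(OCOC)cc1
F2 | step 5 | methyl (3R,5S,6S)-3,5-dihydroxy-6-(methoxymethoxy)-7-[4-(methoxymethoxy)phenyl]heptanoate | COC(=O)C[C@H](O)C[C@H](O)[C@@H](OCOC)Cc1ccc(OCOC)cc1
F3 | step 5 | (4R,6S)-4-hydroxy-6-[(1S)-1-(methoxymethoxy)-2-[4-(methoxymethoxy)phenyl]ethyl]oxan-2-one | O=C1C[C@H](O)C[C@@H]([C@@H](OCOC)Cc2ccc(OCOC)cc2)O1
F4 | step 7 | (3S,5S,6S)-6-(methoxymethoxy)-7-[4-(methoxymethoxy)phenyl]heptane-1,3,5-triol | OCC[C@H](O)C[C@H](O)[C@@H](OCOC)Cc1ccc(OCOC)cc1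
F5 | step 7 | (3R,5S,6S)-1-bromo-6-(methoxymethoxy)-7-[4-(methoxymethoxy)phenyl]heptane-3,5-diol | BrCC[C@H](O)C[C@H](O)[C@@H](OCOC)Cc1ccc(OCOC)cc1
F6 | step 7 | 4-bromo-2-methoxy-1-(methoxymethoxy)benzene | COCOc1ccc(Br)cc1OC
F7 | step 7 | (2S,3S,5S)-7-[3-methoxy-4-(methoxymethoxy)phenyl]-2-(methoxymethoxy)-1-[4-(methoxymethoxy)phenyl]heptane-3,5-diol | COc1cc(CC[C@H](O)C[C@H](O)[C@@H](OCOC)Cc2ccc(OCOC)cc2)ccc1OCOC
F8 | step 8 | (1RS,3S,5S,6S)-1-(4-hydroxy-3-methoxyphenyl)-6-(methoxymethoxy)-7-[4-(methoxymethoxy)phenyl]heptane-1,3,5-triol | COc1cc(C(O)C[C@H](O)C[C@H](O)[C@@H](OCOC)Cc2ccc(OCOC)cc2)ccc1O
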